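Its constants belong to no real substance; the result is computed.

Substrate left over beside target is no bystander, since the two react to side product, and that leftover is what my colleague and I argued about at the board.

    substrate + free catalyst → catalyst intermediate A (k1 = 0.0026 M⁻¹ s⁻¹)
    catalyst intermediate A → catalyst intermediate B (k2 = 0.21 s⁻¹)
    coupling partner + catalyst intermediate B ⇌ catalyst intermediate C (K3 = 0.23 M⁻¹, k3 = 0.026 M⁻¹ s⁻¹)
    catalyst intermediate C → free catalyst + target (k4 = 0.28 s⁻¹)
    substrate + target → side product (k5 = 4.7 × 10⁻⁶ M⁻¹ s⁻¹)

| flask | substrate | coupling partner | free catalyst | time |
|---|---|---|---|---|
| west | 0.50 M | 0.900 M | 4.5 mM | 4.0 d |
| south-east | 1.0 M | 0.900 M | 4.5 mM | 4.0 d |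
| north-west | 2.0 M | 0.900 M | 4.5 mM | 4.0 d |

- [target] at the end for west, south-east, north-west, in this order
- the shape of the row from first to last (falls, then rises / rises, then falls / falls all the way / hardly changes / rises all the way)

- percent here means substrate units held: one side product counts as two
- "hardly changes" means that all values lie within two and a half points (for a concentration: within two and a half percent of the largest)
- run time (west): 4.0 d

She held the limiting-reagent view: each target takes one substrate and one coupling partner, so the row is the smaller charge, 0.500 M, 0.900 M, 0.900 M, rising and then level.

I held that free catalyst can be frozen at its charge. In west, a free catalyst takes up substrate at 0.00130 s⁻¹, while catalyst intermediate B meets coupling partner at 0.0234 s⁻¹, faster than that, so free catalyst is the resting state while partner stands. Catalyst then makes target in proportion to [substrate], and the side reaction eats target in proportion to [substrate] too, so [substrate] drops out of their ratio. What remains is P* = 2.49 M, the crossover level: the [target] at which the side reaction removes target as fast as catalyst makes it.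

Averaged over the rise, a kept target costs about one plus [target]/P* substrates. With substrate used up, and the charge put in place of [target] inside that bracket, kept target is roughly the charge divided by one plus charge/P*, which for south-east gives 0.713 M. Partner used is the mean of charge and kept target, 0.857 M, less than the 0.900 M charged, so on this reckoning partner lasts in south-east.

For north-west the same reckoning asks for 1.55 M of partner, more than the charge, so there she is right about the limiting reagent. With frozen catalyst, and counting step 1 as the one draw on substrate, I estimate that partner goes in about 0.591 d, and each target made adds net one minus [target]/P*, so I estimate that [target] reaches 0.755 M. After that, each target lost takes one substrate with it, so [substrate] minus [target] stays at 0.200 M, and the remaining 3.41 d of side reaction leaves 0.299 M.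

The forecast, 0.41 M, 0.7 M, 0.32 M, rises, then falls, spoke of “leaving excess substrate that eats the target”, and its last two points stand a little from my 0.713 M and 0.299 M.

The flasks end at 0.413 M, 0.700 M and 0.309 M: rises, then falls. Her view keeps west, below the turn at 1.1 M: there substrate, the smaller charge, ended at 1.2% of what was charged.

In north-west the catalytic steps ran while coupling partner stood, and at 2.00 d partner was down to 0.00663% of its charge with catalyst intermediate B at 99.9% of the catalyst, after which substrate and target fell together, their gap reading 0.196 M then and 0.195 M at 4.00 d. In west free catalyst stood at 98.2% at 2.00 d, coupling partner ended at 50% of its charge, and P* applied to this charge gives 0.416 M for a flask holding 0.413 M at 4.00 d.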